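**Retrosynthetic overview** (azulene numbering of the target: C3 isopropyl carbinol, C3a ring-fusion CH, C4 acyloxy carbon, C5=C6(CH3), C7 ketone, C8 carbinol, C8a angular C–CH3)
1. Feature: with C3 taken back to a ketone, the ring-fusion CH C3a is its α-carbon and the quaternary C8a is its β-carbon, and C3a is bonded to the carbinol C4. This is a conjugate addition–aldol pattern on a cyclopentenone.
2. Late disconnections: the C4–O anisoate (acylation); the seven-membered ring at C6–C7 (Z-alkenyllithium onto a Weinreb amide); the C8 hydroxyl (auxiliary-controlled enolate hydroxylation of the acetic arm); the C3–isopropyl bond (organocerium addition).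
3. Key disconnections: C8a–CH3 and C3a–C4, made in one flask by copper-catalysed asymmetric methyl transfer from trimethylaluminium to ethyl 2-(3-oxocyclopent-1-en-1-yl)acetate and aldol capture of the aluminium enolate by (Z)-3-iodobut-2-enal.
4. Ring order: the five-membered ring is bought as 3-ethoxycyclopentenone; the seven-membered ring is closed late, after all five stereocentres are in place.

Key step: step 4

Assumption: of the two antipodes of the phosphoramidite ligand, the one that sends methyl to the Si face of C3 of enone 5 is used; it is written as (S,S) and would be exchanged for (R,R) if the first run shows the opposite sense.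

**Step 1**
Reactants: 1 3-ethoxycyclopent-2-en-1-one; 2 ethyl acetate
Product: 5 ethyl 2-(3-oxocyclopent-1-en-1-yl)acetate, via ethyl lithioacetate 3 (not isolated), via lithium alkoxide adduct 4 (not isolated)
Conditions: LiN(iPr)2 (1.1 equiv), 2 (1.1 equiv), THF, −78 °C; 1, −78 → 0 °C; 2 M aq. HCl, rt
Reagents that add atoms: water, O
Why: Stork–Danheiser sequence, in which the ester enolate adds 1,2 to the vinylogous ester and acid hydrolysis of the enol ether with loss of water transposes the carbonyl to give the β-substituted cyclopentenone.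

**Step 2**
Reactants: 6 but-2-yn-1-ol
Product: 8 (2Z)-3-iodobut-2-en-1-ol, via cyclic alkenylalanate 7 (not isolated)
Conditions: NaAlH2(OCH2CH2OMe)2 (1.6 equiv), THF, 0 °C → rt; EtOAc (0.5 equiv); I2 (1.6 equiv), THF, −78 → 0 °C; aq. Na2S2O3, aq. KNaC4H4O6
Reagents that add atoms: iodine, II
Why: Hydroxyl-directed trans-hydroalumination of the propargylic alcohol places aluminium on C3 in the five-membered alanate, and iododealumination with retention gives the Z iodoalkene.

**Step 3**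
Reactants: 8 (2Z)-3-iodobut-2-en-1-ol
Product: 9 (2Z)-3-iodobut-2-enal
Conditions: MnO2 (activated, 15 equiv), CH2Cl2, rt, dark; filtered and used at once
Reagents that add atoms: none
Why: Allylic alcohol oxidation with MnO2 is neutral and stops at the enal, and immediate use should prevent Z-to-E isomerisation.

**Step 4**
Reactants: 5 ethyl 2-(3-oxocyclopent-1-en-1-yl)acetate; 10 trimethylaluminium; 9 (2Z)-3-iodobut-2-enal
Product: 12 ethyl 2-[(1R,2S)-2-[(1R,2Z)-1-hydroxy-3-iodobut-2-en-1-yl]-1-methyl-3-oxocyclopentyl]acetate, via aluminium enolate 11 (not isolated)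
Conditions: Cu(O2CC4H3S) (copper thiophene-2-carboxylate, 5 mol%), 6-{bis[(1S)-1-(naphthalen-2-yl)ethyl]amino}dibenzo[d,f][1,3,2]dioxaphosphepine (10 mol%), 10 (1.4 equiv), Et2O, −30 °C, 16 h; then 9 (2.5 equiv), THF, −78 → −40 °C; aq. KNaC4H4O6
Reagents that add atoms: none
Why: Me3Al transfers a methyl group to the phosphoramidite-bound monovalent copper, which delivers it to C3 of enone 5 (π-complex, cupration of the β-carbon, reductive elimination) and leaves the regiodefined dimethylaluminium enolate 11; this is the known copper-catalysed asymmetric conjugate addition of trialkylaluminium reagents to β-substituted cyclic enones, run as a three-component coupling by aldol trapping. No ring is closed; the two new skeletal bonds are C8a–CH3 and C3a–C4. The quaternary centre is set by the ligand, which must send methyl to the Si face of C3. The ring α-carbon is set by the substrate, the aldehyde approaching the enolate face anti to the larger CH2CO2Et arm, and the carbinol centre by a Zimmerman–Traxler chair of the ring-locked E enolate with the alkenyl group equatorial, which gives the anti aldol. The step needs site selectivity (only the C2 enolate exists, because it is formed by the conjugate addition and does not equilibrate cold), 1,2-addition to the iodo-enal (secured by the closed aluminium-bound transition state, with excess aldehyde absorbing residual Me3Al) and retention of the Z iodoalkene (low temperature, fresh 9).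

**Step 5**
Reactants: 12 ethyl 2-[(1R,2S)-2-[(1R,2Z)-1-hydroxy-3-iodobut-2-en-1-yl]-1-methyl-3-oxocyclopentyl]acetate
Product: 13 ethyl 2-[(1R,2S)-2-[(1R,2Z)-3-iodo-1-[(2-methoxypropan-2-yl)oxy]but-2-en-1-yl]-1-methyl-3-oxocyclopentyl]acetate
Conditions: 2-methoxypropene (3 equiv), PPTS (5 mol%), CH2Cl2, 0 °C; Et3N
Reagents that add atoms: 2-methoxypropene, COC(C)=C
Why: Acid-catalysed addition of the alcohol to the enol ether (mixed-ketal protection) blocks retro-aldol and lactonisation and places the future acetonide carbon on the C4 oxygen.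

**Step 6**
Reactants: 13 ethyl 2-[(1R,2S)-2-[(1R,2Z)-3-iodo-1-[(2-methoxypropan-2-yl)oxy]but-2-en-1-yl]-1-methyl-3-oxocyclopentyl]acetate
Product: 15 ethyl 2-[(4R,4aS,5R,7aR)-4-[(1Z)-2-iodoprop-1-en-1-yl]-2,2,5-trimethyl-7a-(propan-2-yl)hexahydrocyclopenta[d][1,3]dioxin-5-yl]acetate, via tertiary carbinol 14 (not isolated)
Conditions: CeCl3 (anhydrous, 2.5 equiv), iPrMgCl (2.2 equiv), THF, −78 → −50 °C; H2O; crude, PPTS (10 mol%), 4 Å MS, CH2Cl2, rt
Reagents that add atoms: isopropylmagnesium chloride, CC(C)[Mg]Cl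
Why: Imamoto organocerium 1,2-addition, in which the weakly basic isopropylcerium reagent should add to the hindered ketone without enolisation, β-elimination or hydride transfer and spare the neopentyl-type ester, attacking anti to the bulky C2 side chain so that the new hydroxyl is cis to it; acid-catalysed intramolecular transketalisation then closes the acetonide with loss of methanol.

**Step 7**
Reactants: 15 ethyl 2-[(4R,4aS,5R,7aR)-4-[(1Z)-2-iodoprop-1-en-1-yl]-2,2,5-trimethyl-7a-(propan-2-yl)hexahydrocyclopenta[d][1,3]dioxin-5-yl]acetate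
Product: 16 2-[(4R,4aS,5R,7aR)-4-[(1Z)-2-iodoprop-1-en-1-yl]-2,2,5-trimethyl-7a-(propan-2-yl)hexahydrocyclopenta[d][1,3]dioxin-5-yl]acetic acid
Conditions: LiOH·H2O (5 equiv), THF/MeOH/H2O 3:1:1, 40 °C; 0.5 M aq. HCl to pH 4, 0 °C
Reagents that add atoms: lithium hydroxide, [Li+].[OH-]
Why: Saponification of the ethyl ester, which the acetonide and the iodoalkene tolerate; no stereocentre is touched.

**Step 8**
Reactants: 16 2-[(4R,4aS,5R,7aR)-4-[(1Z)-2-iodoprop-1-en-1-yl]-2,2,5-trimethyl-7a-(propan-2-yl)hexahydrocyclopenta[d][1,3]dioxin-5-yl]acetic acid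
Product: 18 (4R)-4-benzyl-3-{2-[(4R,4aS,5R,7aR)-4-[(1Z)-2-iodoprop-1-en-1-yl]-2,2,5-trimethyl-7a-(propan-2-yl)hexahydrocyclopenta[d][1,3]dioxin-5-yl]acetyl}-1,3-oxazolidin-2-one, via mixed pivalic anhydride 17 (not isolated)
Conditions: t-BuCOCl (1.1 equiv), Et3N (2.5 equiv), THF, −20 °C; LiCl (1.2 equiv), (R)-4-benzyl-1,3-oxazolidin-2-one (1.2 equiv), −20 °C → rt
Reagents that add atoms: (R)-4-benzyl-1,3-oxazolidin-2-one, O=C1N[C@H](Cc2ccccc2)CO1
Why: N-acylation of the Evans oxazolidinone through the mixed pivalic anhydride (LiCl/Et3N method), attacked at the less hindered carbonyl; material from the minor enantiomer of step 4 becomes a diastereomer here and should be removable by chromatography.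

**Step 9**
Reactants: 18 (4R)-4-benzyl-3-{2-[(4R,4aS,5R,7aR)-4-[(1Z)-2-iodoprop-1-en-1-yl]-2,2,5-trimethyl-7a-(propan-2-yl)hexahydrocyclopenta[d][1,3]dioxin-5-yl]acetyl}-1,3-oxazolidin-2-one
Product: 20 (4R)-4-benzyl-3-{(2R)-2-hydroxy-2-[(4R,4aS,5S,7aR)-4-[(1Z)-2-iodoprop-1-en-1-yl]-2,2,5-trimethyl-7a-(propan-2-yl)hexahydrocyclopenta[d][1,3]dioxin-5-yl]acetyl}-1,3-oxazolidin-2-one, via sodium Z-enolate 19 (not isolated)
Conditions: NaN(SiMe3)2 (1.2 equiv), THF, −78 °C; 2-(benzenesulfonyl)-3-phenyloxaziridine (1.5 equiv), −78 °C; AcOH, −78 °C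
Reagents that add atoms: 2-(benzenesulfonyl)-3-phenyloxaziridine, O=S(=O)(c1ccccc1)N1OC1c1ccccc1
Why: Evans asymmetric enolate hydroxylation with the Davis oxaziridine: the chelated Z sodium imide enolate is oxidised on the face opposite the benzyl group of the (R)-auxiliary, which sets the (R)-carbinol (C8) by auxiliary control, since the adjacent quaternary carbon offers little bias of its own.

**Step 10**
Reactants: 20 (4R)-4-benzyl-3-{(2R)-2-hydroxy-2-[(4R,4aS,5S,7aR)-4-[(1Z)-2-iodoprop-1-en-1-yl]-2,2,5-trimethyl-7a-(propan-2-yl)hexahydrocyclopenta[d][1,3]dioxin-5-yl]acetyl}-1,3-oxazolidin-2-one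
Product: 21 (2R)-2-hydroxy-2-[(4R,4aS,5S,7aR)-4-[(1Z)-2-iodoprop-1-en-1-yl]-2,2,5-trimethyl-7a-(propan-2-yl)hexahydrocyclopenta[d][1,3]dioxin-5-yl]-N-methoxy-N-methylacetamide
Conditions: MeNH(OMe)·HCl (4 equiv), AlMe3 (4 equiv), CH2Cl2, 0 °C; then 20, −10 °C → rt; aq. KNaC4H4O6
Reagents that add atoms: N,O-dimethylhydroxylamine hydrochloride, Cl.CNOC
Why: Weinreb transamination of the imide by the aluminium amide, in which the free α-hydroxyl as its aluminium alkoxide activates the exocyclic carbonyl and directs cleavage there; the auxiliary is released.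

**Step 11**
Reactants: 21 (2R)-2-hydroxy-2-[(4R,4aS,5S,7aR)-4-[(1Z)-2-iodoprop-1-en-1-yl]-2,2,5-trimethyl-7a-(propan-2-yl)hexahydrocyclopenta[d][1,3]dioxin-5-yl]-N-methoxy-N-methylacetamide
Product: 22 (2R)-2-[(tert-butyldimethylsilyl)oxy]-2-[(4R,4aS,5S,7aR)-4-[(1Z)-2-iodoprop-1-en-1-yl]-2,2,5-trimethyl-7a-(propan-2-yl)hexahydrocyclopenta[d][1,3]dioxin-5-yl]-N-methoxy-N-methylacetamide
Conditions: t-BuMe2SiOTf (1.3 equiv), 2,6-lutidine (3 equiv), CH2Cl2, −78 → −20 °C
Reagents that add atoms: tert-butyldimethylsilyl trifluoromethanesulfonate, CC(C)(C)[Si](C)(C)OS(=O)(=O)C(F)(F)F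
Why: Silyl triflate silylation of the only free hydroxyl masks the C8 oxygen through the ring closure and the later acylation.

**Step 12**
Reactants: 22 (2R)-2-[(tert-butyldimethylsilyl)oxy]-2-[(4R,4aS,5S,7aR)-4-[(1Z)-2-iodoprop-1-en-1-yl]-2,2,5-trimethyl-7a-(propan-2-yl)hexahydrocyclopenta[d][1,3]dioxin-5-yl]-N-methoxy-N-methylacetamide
Product: 25 (3R,3aS,4S,8R,8aS)-8-[(tert-butyldimethylsilyl)oxy]-3,4-(isopropylidenedioxy)-6,8a-dimethyl-3-(propan-2-yl)-2,3,3a,4,8,8a-hexahydroazulen-7(1H)-one, via alkenyllithium 23 (not isolated), via lithium hemiaminal alkoxide 24 (not isolated)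
Conditions: t-BuLi (2.1 equiv), THF, −78 °C, then → −30 °C; AcOH, −78 °C
Reagents that add atoms: none
Why: Iodine–lithium exchange with retention of the Z geometry followed by intramolecular Weinreb ketone synthesis (7-exo-trig acylation of the alkenyllithium); the chelated tetrahedral intermediate holds until the quench, so the enone appears only on work-up and C8 is never exposed to base as a ketone α-carbon, while the acetonide rules out silyl migration to the carbanion.

**Step 13**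
Reactants: 25 (3R,3aS,4S,8R,8aS)-8-[(tert-butyldimethylsilyl)oxy]-3,4-(isopropylidenedioxy)-6,8a-dimethyl-3-(propan-2-yl)-2,3,3a,4,8,8a-hexahydroazulen-7(1H)-one
Product: 26 (3R,3aS,4S,8R,8aS)-8-[(tert-butyldimethylsilyl)oxy]-3,4-dihydroxy-6,8a-dimethyl-3-(propan-2-yl)-2,3,3a,4,8,8a-hexahydroazulen-7(1H)-one
Conditions: PPTS (0.3 equiv), MeOH, 40 °C
Reagents that add atoms: none
Why: Acid-catalysed transketalisation to methanol opens the acetonide, while the hindered silyl ether next to the ketone should survive this weak acid.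

**Step 14**
Reactants: 26 (3R,3aS,4S,8R,8aS)-8-[(tert-butyldimethylsilyl)oxy]-3,4-dihydroxy-6,8a-dimethyl-3-(propan-2-yl)-2,3,3a,4,8,8a-hexahydroazulen-7(1H)-one; 27 4-methoxybenzoyl chloride
Product: 28 (3R,3aS,4S,8R,8aS)-8-[(tert-butyldimethylsilyl)oxy]-3-hydroxy-6,8a-dimethyl-7-oxo-3-(propan-2-yl)-1,2,3,3a,4,7,8,8a-octahydroazulen-4-yl 4-methoxybenzoate
Conditions: 27 (3 equiv), Et3N (5 equiv), DMAP (1 equiv), CH2Cl2, 0 °C → rt
Reagents that add atoms: none
Why: DMAP-catalysed acylation of the only free secondary alcohol with retention at C4; the tertiary alcohol is too hindered to react.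

**Step 15**
Reactants: 28 (3R,3aS,4S,8R,8aS)-8-[(tert-butyldimethylsilyl)oxy]-3-hydroxy-6,8a-dimethyl-7-oxo-3-(propan-2-yl)-1,2,3,3a,4,7,8,8a-octahydroazulen-4-yl 4-methoxybenzoate
Product: 29 (3R,3aS,4S,8R,8aS)-3,8-dihydroxy-6,8a-dimethyl-7-oxo-3-(propan-2-yl)-1,2,3,3a,4,7,8,8a-octahydroazulen-4-yl 4-methoxybenzoate
Conditions: HF·pyridine, pyridine, THF, 0 °C → rt
Reagents that add atoms: none
Why: Fluoride desilylation under buffered, weakly acidic conditions, which should spare the anisoate, the enone and the tertiary alcohol and avoid acyl migration or epimerisation at C8.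

**Compound list**
1 | 3-ethoxycyclopent-2-en-1-one | CCOC1=CC(=O)CC1 | starting material
2 | ethyl acetate | CCOC(C)=O | starting material
3 | ethyl lithioacetate (lithium enolate of ethyl acetate) | C=C(O[Li])OCC | intermediate
4 | lithium 3-ethoxy-1-(2-ethoxy-2-oxoethyl)cyclopent-2-en-1-olate (racemic 1,2-adduct) | CCOC(=O)CC1(O[Li])C=C(OCC)CC1 | intermediate
5 | ethyl 2-(3-oxocyclopent-1-en-1-yl)acetate | CCOC(=O)CC1=CC(=O)CC1 | intermediate
6 | but-2-yn-1-ol | CC#CCO | starting material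
7 | sodium cyclic alkenylalanate (five-membered O–CH2–CH=C(CH3)–Al ring, two 2-methoxyethoxy groups on aluminium) | CC1=CCO[Al-]1(OCCOC)OCCOC.[Na+] | intermediate
8 | (2Z)-3-iodobut-2-en-1-ol | OC/C=C(/C)I | intermediate
9 | (2Z)-3-iodobut-2-enal | O=C/C=C(/C)I | intermediate
10 | trimethylaluminium | C[Al](C)C | starting material
11 | ethyl 2-[(1R)-3-[(dimethylalumanyl)oxy]-1-methylcyclopent-2-en-1-yl]acetate | CCOC(=O)C[C@@]1(C)CCC(O[Al](C)C)=C1 | intermediate
12 | ethyl 2-[(1R,2S)-2-[(1R,2Z)-1-hydroxy-3-iodobut-2-en-1-yl]-1-methyl-3-oxocyclopentyl]acetate | O[C@@H](/C=C(/C)I)[C@H]1C(=O)CC[C@]1(C)CC(=O)OCC | intermediate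
13 | ethyl 2-[(1R,2S)-2-[(1R,2Z)-3-iodo-1-[(2-methoxypropan-2-yl)oxy]but-2-en-1-yl]-1-methyl-3-oxocyclopentyl]acetate | COC(C)(C)O[C@@H](/C=C(/C)I)[C@H]1C(=O)CC[C@]1(C)CC(=O)OCC | intermediate
14 | ethyl 2-[(1R,2S,3R)-3-hydroxy-2-[(1R,2Z)-3-iodo-1-[(2-methoxypropan-2-yl)oxy]but-2-en-1-yl]-1-methyl-3-(propan-2-yl)cyclopentyl]acetate | COC(C)(C)O[C@@H](/C=C(/C)I)[C@H]1[C@](O)(C(C)C)CC[C@]1(C)CC(=O)OCC | intermediate
15 | ethyl 2-[(4R,4aS,5R,7aR)-4-[(1Z)-2-iodoprop-1-en-1-yl]-2,2,5-trimethyl-7a-(propan-2-yl)hexahydrocyclopenta[d][1,3]dioxin-5-yl]acetate | CC1(C)O[C@@H](/C=C(/C)I)[C@H]2[C@](O1)(C(C)C)CC[C@]2(C)CC(=O)OCC | intermediate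
16 | 2-[(4R,4aS,5R,7aR)-4-[(1Z)-2-iodoprop-1-en-1-yl]-2,2,5-trimethyl-7a-(propan-2-yl)hexahydrocyclopenta[d][1,3]dioxin-5-yl]acetic acid | CC1(C)O[C@@H](/C=C(/C)I)[C@H]2[C@](O1)(C(C)C)CC[C@]2(C)CC(=O)O | intermediate
17 | mixed anhydride of acid 16 with pivalic acid | CC1(C)O[C@@H](/C=C(/C)I)[C@H]2[C@](O1)(C(C)C)CC[C@]2(C)CC(=O)OC(=O)C(C)(C)C | intermediate
18 | (4R)-4-benzyl-3-{2-[(4R,4aS,5R,7aR)-4-[(1Z)-2-iodoprop-1-en-1-yl]-2,2,5-trimethyl-7a-(propan-2-yl)hexahydrocyclopenta[d][1,3]dioxin-5-yl]acetyl}-1,3-oxazolidin-2-one | CC1(C)O[C@@H](/C=C(/C)I)[C@H]2[C@](O1)(C(C)C)CC[C@]2(C)CC(=O)N3[C@H](Cc4ccccc4)COC3=O | intermediate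
19 | sodium (Z)-enolate of imide 18 | CC1(C)O[C@@H](/C=C(/C)I)[C@H]2[C@](O1)(C(C)C)CC[C@]2(C)/C=C(\O[Na])N3[C@H](Cc4ccccc4)COC3=O | intermediate
20 | (4R)-4-benzyl-3-{(2R)-2-hydroxy-2-[(4R,4aS,5S,7aR)-4-[(1Z)-2-iodoprop-1-en-1-yl]-2,2,5-trimethyl-7a-(propan-2-yl)hexahydrocyclopenta[d][1,3]dioxin-5-yl]acetyl}-1,3-oxazolidin-2-one | CC1(C)O[C@@H](/C=C(/C)I)[C@H]2[C@](O1)(C(C)C)CC[C@]2(C)[C@@H](O)C(=O)N3[C@H](Cc4ccccc4)COC3=O | intermediate
21 | (2R)-2-hydroxy-2-[(4R,4aS,5S,7aR)-4-[(1Z)-2-iodoprop-1-en-1-yl]-2,2,5-trimethyl-7a-(propan-2-yl)hexahydrocyclopenta[d][1,3]dioxin-5-yl]-N-methoxy-N-methylacetamide | CC1(C)O[C@@H](/C=C(/C)I)[C@H]2[C@](O1)(C(C)C)CC[C@]2(C)[C@@H](O)C(=O)N(C)OC | intermediate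
22 | (2R)-2-[(tert-butyldimethylsilyl)oxy]-2-[(4R,4aS,5S,7aR)-4-[(1Z)-2-iodoprop-1-en-1-yl]-2,2,5-trimethyl-7a-(propan-2-yl)hexahydrocyclopenta[d][1,3]dioxin-5-yl]-N-methoxy-N-methylacetamide | CC1(C)O[C@@H](/C=C(/C)I)[C@H]2[C@](O1)(C(C)C)CC[C@]2(C)[C@@H](O[Si](C)(C)C(C)(C)C)C(=O)N(C)OC | intermediate
23 | Z-alkenyllithium from 22 (lithium in place of iodine) | CC1(C)O[C@@H](/C=C(/C)[Li])[C@H]2[C@](O1)(C(C)C)CC[C@]2(C)[C@@H](O[Si](C)(C)C(C)(C)C)C(=O)N(C)OC | intermediate
24 | lithium hemiaminal alkoxide (tetrahedral adduct at C7, configuration at C7 undefined) | CC1(C)O[C@H]2C=C(C)C(O[Li])(N(C)OC)[C@H](O[Si](C)(C)C(C)(C)C)[C@@]3(C)CC[C@@](O1)(C(C)C)[C@H]23 | intermediate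
25 | (3R,3aS,4S,8R,8aS)-8-[(tert-butyldimethylsilyl)oxy]-3,4-(isopropylidenedioxy)-6,8a-dimethyl-3-(propan-2-yl)-2,3,3a,4,8,8a-hexahydroazulen-7(1H)-one | CC1(C)O[C@H]2C=C(C)C(=O)[C@H](O[Si](C)(C)C(C)(C)C)[C@@]3(C)CC[C@@](O1)(C(C)C)[C@H]23 | intermediate
26 | (3R,3aS,4S,8R,8aS)-8-[(tert-butyldimethylsilyl)oxy]-3,4-dihydroxy-6,8a-dimethyl-3-(propan-2-yl)-2,3,3a,4,8,8a-hexahydroazulen-7(1H)-one | O[C@H]1C=C(C)C(=O)[C@H](O[Si](C)(C)C(C)(C)C)[C@@]2(C)CC[C@@](O)(C(C)C)[C@H]12 | intermediate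
27 | 4-methoxybenzoyl chloride | COc1ccc(cc1)C(Cl)=O | starting material
28 | (3R,3aS,4S,8R,8aS)-8-[(tert-butyldimethylsilyl)oxy]-3-hydroxy-6,8a-dimethyl-7-oxo-3-(propan-2-yl)-1,2,3,3a,4,7,8,8a-octahydroazulen-4-yl 4-methoxybenzoate | COc1ccc(C(=O)O[C@H]2C=C(C)C(=O)[C@H](O[Si](C)(C)C(C)(C)C)[C@@]3(C)CC[C@@](O)(C(C)C)[C@H]23)cc1 | intermediate
29 | (3R,3aS,4S,8R,8aS)-3,8-dihydroxy-6,8a-dimethyl-7-oxo-3-(propan-2-yl)-1,2,3,3a,4,7,8,8a-octahydroazulen-4-yl 4-methoxybenzoate | COc1ccc(C(=O)O[C@H]2C=C(C)C(=O)[C@H](O)[C@@]3(C)CC[C@@](O)(C(C)C)[C@H]23)cc1 | target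

**Step count**
Total steps: 15. Longest linear sequence: 14 steps (6 → 8 → 9 → 12 → … → 29; the branch from 1 joins at step 4).

**Steps most likely to fail**

Step 4. The aluminium enolate may be too weakly nucleophilic, or residual Me3Al may consume the aldehyde, so that the coupling stalls. The discrimination between CH3 and CH2CO2Et at the enolate carbon may also be only moderate, giving a mixture of ring epimers. Fallback: setting out from 5 and 10, the conjugate addition is run alone and enolate 11 is trapped with trimethylsilyl trifluoromethanesulfonate to give, after non-aqueous work-up, the silyl enol ether ethyl 2-[(1R)-1-methyl-3-[(trimethylsilyl)oxy]cyclopent-2-en-1-yl]acetate F1. A Mukaiyama aldol addition of this enol ether to 9 (BF3·OEt2, CH2Cl2, −78 °C) uses an open transition state in which the bulky Lewis acid–aldehyde complex should attack anti to the ester arm. After separation of carbinol epimers this comes back to the route at 12.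

Step 12. After iodine–lithium exchange the alkenyllithium may be lost by proton transfer from C8–H or by base-induced fragmentation of the N-methoxy amide faster than it closes the trans-fused seven-membered ring. Fallback: setting out from 22, reduction with iBu2AlH (THF, −78 °C) should give the aldehyde (2R)-2-[(tert-butyldimethylsilyl)oxy]-2-[(4R,4aS,5S,7aR)-4-[(1Z)-2-iodoprop-1-en-1-yl]-2,2,5-trimethyl-7a-(propan-2-yl)hexahydrocyclopenta[d][1,3]dioxin-5-yl]acetaldehyde F2. An intramolecular Nozaki–Hiyama–Kishi reaction (CrCl2, catalytic NiCl2, DMF/THF, high dilution) would then close the ring to the allylic alcohol (3R,3aS,4S,8R,8aS)-8-[(tert-butyldimethylsilyl)oxy]-3,4-(isopropylidenedioxy)-6,8a-dimethyl-3-(propan-2-yl)-1,2,3,3a,4,7,8,8a-octahydroazulen-7-ol F3 as a mixture of C7 epimers. Dess–Martin oxidation of both epimers comes back to the route at 25.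

Step 6. The secondary organometallic may act as a base or hydride donor (enolisation with β-elimination of the ketal oxygen, or reduction) and fail to add to the hindered ketone. Fallback: setting out from 13, the smaller sp2 nucleophile isopropenylmagnesium bromide with CeCl3 (THF, −78 °C), which carries no β-hydrogen, should give ethyl 2-[(1R,2S,3S)-3-hydroxy-2-[(1R,2Z)-3-iodo-1-[(2-methoxypropan-2-yl)oxy]but-2-en-1-yl]-1-methyl-3-(prop-1-en-2-yl)cyclopentyl]acetate F4. The same PPTS treatment would close it to ethyl 2-[(4R,4aS,5R,7aS)-4-[(1Z)-2-iodoprop-1-en-1-yl]-2,2,5-trimethyl-7a-(prop-1-en-2-yl)hexahydrocyclopenta[d][1,3]dioxin-5-yl]acetate F5. Diimide reduction of the 1,1-disubstituted alkene (excess 2-nitrobenzenesulfonohydrazide, Et3N, CH2Cl2, rt), which leaves the trisubstituted iodoalkene alone, comes back to the route at 15.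

**Further compounds**
F1 | step 4 | ethyl 2-[(1R)-1-methyl-3-[(trimethylsilyl)oxy]cyclopent-2-en-1-yl]acetate | CCOC(=O)C[C@@]1(C)CCC(O[Si](C)(C)C)=C1
F2 | step 12 | (2R)-2-[(tert-butyldimethylsilyl)oxy]-2-[(4R,4aS,5S,7aR)-4-[(1Z)-2-iodoprop-1-en-1-yl]-2,2,5-trimethyl-7a-(propan-2-yl)hexahydrocyclopenta[d][1,3]dioxin-5-yl]acetaldehyde | CC1(C)O[C@@H](/C=C(/C)I)[C@H]2[C@](O1)(C(C)C)CC[C@]2(C)[C@@H](O[Si](C)(C)C(C)(C)C)C=O
F3 | step 12 | (3R,3aS,4S,8R,8aS)-8-[(tert-butyldimethylsilyl)oxy]-3,4-(isopropylidenedioxy)-6,8a-dimethyl-3-(propan-2-yl)-1,2,3,3a,4,7,8,8a-octahydroazulen-7-ol (C7 epimers) | CC1(C)O[C@H]2C=C(C)C(O)[C@H](O[Si](C)(C)C(C)(C)C)[C@@]3(C)CC[C@@](O1)(C(C)C)[C@H]23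
F4 | step 6 | ethyl 2-[(1R,2S,3S)-3-hydroxy-2-[(1R,2Z)-3-iodo-1-[(2-methoxypropan-2-yl)oxy]but-2-en-1-yl]-1-methyl-3-(prop-1-en-2-yl)cyclopentyl]acetate | COC(C)(C)O[C@@H](/C=C(/C)I)[C@H]1[C@](O)(C(C)=C)CC[C@]1(C)CC(=O)OCC
F5 | step 6 | ethyl 2-[(4R,4aS,5R,7aS)-4-[(1Z)-2-iodoprop-1-en-1-yl]-2,2,5-trimethyl-7a-(prop-1-en-2-yl)hexahydrocyclopenta[d][1,3]dioxin-5-yl]acetate | CC1(C)O[C@@H](/C=C(/C)I)[C@H]2[C@](O1)(C(C)=C)CC[C@]2(C)CC(=O)OCC
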